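**Retrosynthetic overview**
1. Flavonoid numbering is used: O1, C2, C3, C4, C4a, C5–C8, C8a. Ring A is the benzo ring, ring B the 2-aryl group, ring C the pyranone. The last event is hydrogenolysis of four benzyl ethers.
2. Ring C is the only ring to be built. It closes at C3–C4 by a visible-light acylsilane–aldehyde coupling: an aroylsilane at C4 becomes a nucleophilic siloxycarbene that adds to a formyl group at C3. Silicon is a traceless umpolung group that ends on O3 and is removed in the same flask.
3. Enabling feature: C4(=O)–C3H(OH) is an acyloin whose carbonyl carbon sits on ring A ortho to O1. The two-atom link O1–C2 therefore holds the C3 formyl carbon at six-ring distance from C4, and ring B on C2 together with the C2–O1 dipole decides the face of C3.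
4. C2 is set beforehand by iridium-catalysed asymmetric allylic etherification of a ring A salicylaldehyde with a cinnamyl carbonate. CHO → C(O)SiMe2Ph and vinyl → CHO then give the photosubstrate.
5. The salicylaldehyde comes from 3,5-bis(benzyloxy)phenol by boron-templated ortho-benzylation and ortho-formylation. 4-(Benzyloxy)benzaldehyde supplies both ring B and the C8 benzyl group.

Key step: step 11

Assumption: the (Sa,Sc,Sc) phosphoramidite is taken to give the (S)-allyl aryl ether, by analogy with cinnamyl carbonates and heteroatom nucleophiles. If the opposite sense were found, the equally available (Ra,Rc,Rc) ligand would be used.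

**Step 1**
Reactants: 1 3,5-bis(benzyloxy)phenol; 2 4-(benzyloxy)benzaldehyde
Product: 3 5,7-bis(benzyloxy)-4-[4-(benzyloxy)phenyl]-2-phenyl-4H-1,3,2-benzodioxaborinine (racemic)
Conditions: PhB(OH)2 (1.1 equiv), EtCO2H (cat.), toluene, reflux, Dean–Stark trap
Reagents that add atoms: phenylboronic acid OB(O)c1ccccc1
Why: Boronate-templated ortho-hydroxyalkylation, in which the mixed phenyl boronate of the phenol delivers the aldehyde only to an ortho carbon; the two ortho positions of 1 are equivalent, the para position is out of reach, and the racemic benzhydrylic centre is erased in step 2.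

**Step 2**
Reactants: 3 benzodioxaborinine
Product: 4 3,5-bis(benzyloxy)-2-[4-(benzyloxy)benzyl]phenol
Conditions: Et3SiH (3 equiv), CF3CO2H, CH2Cl2, 0 °C; aqueous work-up
Reagents that add atoms: none
Why: Ionic hydrogenation, in which acid ionises the doubly aryl-stabilised benzhydrylic C–O bond and Et3SiH delivers hydride, while the aryl benzyl ethers should survive at 0 °C and the work-up hydrolyses the boronate.

**Step 3**
Reactants: 4 ortho-benzylphenol
Product: 5 4,6-bis(benzyloxy)-3-[4-(benzyloxy)benzyl]-2-hydroxybenzaldehyde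
Conditions: MgCl2 (2 equiv), Et3N (4 equiv), (CH2O)n (6 equiv), MeCN, reflux; 1 M HCl work-up
Reagents that add atoms: paraformaldehyde, reacting as formaldehyde C=O
Why: Casnati–Skattebøl ortho-formylation, in which the magnesium phenoxide binds formaldehyde and directs it to the only free ortho carbon, and a second formaldehyde takes up hydride from the salicyl alkoxide, so the position between the two benzyloxy groups is not attacked.

**Step 4**
Reactants: 2 4-(benzyloxy)benzaldehyde
Product: 6 ethyl (E)-3-[4-(benzyloxy)phenyl]acrylate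
Conditions: Ph3P=CHCO2Et (1.1 equiv), toluene, 80 °C
Reagents that add atoms: (carbethoxymethylene)triphenylphosphorane CCOC(=O)C=P(c1ccccc1)(c1ccccc1)c1ccccc1
Why: Wittig olefination with a stabilised ylide, which should give the E-cinnamate from an aromatic aldehyde.

**Step 5**
Reactants: 6 ethyl cinnamate
Product: 7 (E)-3-[4-(benzyloxy)phenyl]prop-2-en-1-ol
Conditions: i-Bu2AlH (2.2 equiv), CH2Cl2, −78 to 0 °C; aq. potassium sodium tartrate
Reagents that add atoms: none
Why: 1,2-Reduction of an enoate with i-Bu2AlH, which leaves the alkene geometry and the benzyl ether untouched.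

**Step 6**
Reactants: 7 cinnamyl alcohol
Product: 8 (E)-3-[4-(benzyloxy)phenyl]allyl methyl carbonate
Conditions: ClCO2Me (1.2 equiv), pyridine (1.5 equiv), CH2Cl2, 0 °C
Reagents that add atoms: methyl chloroformate COC(=O)Cl
Why: O-Acylation of a primary allylic alcohol, which installs the leaving group needed for the allylic substitution.

**Step 7**
Reactants: 5 salicylaldehyde; 8 cinnamyl carbonate
Product: 9 (S)-4,6-bis(benzyloxy)-3-[4-(benzyloxy)benzyl]-2-{1-[4-(benzyloxy)phenyl]allyloxy}benzaldehyde
Conditions: [Ir(cod)Cl]2 (2 mol %), (Sa,Sc,Sc)-O,O'-(1,1'-binaphthyl-2,2'-diyl)-N,N-bis(1-phenylethyl)phosphoramidite (4 mol %), 1,5,7-triazabicyclo[4.4.0]dec-5-ene (8 mol %, catalyst activation), THF, 50 °C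
Reagents that add atoms: none
Why: Iridium-catalysed asymmetric allylic etherification, in which the cyclometalated iridium–phosphoramidite complex ionises 8 to an η3-allyl species; the phenoxide of 5 (freed by the methoxide released on decarboxylation) attacks it at the aryl-bearing terminus anti to the metal, so the branched ether forms and the ligand sets C2 as (S), a descriptor that becomes (R) without any change in space once vinyl is turned into formyl.

**Step 8**
Reactants: 9 (S)-allyl aryl ether aldehyde
Product: 10 {4,6-bis(benzyloxy)-3-[4-(benzyloxy)benzyl]-2-[(S)-1-[4-(benzyloxy)phenyl]allyloxy]phenyl}[dimethyl(phenyl)silyl]methanol (both carbinol epimers)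
Conditions: PhMe2SiLi (1.2 equiv), THF, −78 °C; AcOH in THF at −78 °C
Reagents that add atoms: dimethyl(phenyl)silyllithium [Li][Si](C)(C)c1ccccc1
Why: 1,2-Addition of a silyllithium to an aldehyde, where the cold acidic quench and the electron-rich ring A disfavour Brook rearrangement of the alkoxide, and the mixed carbinol centre does not matter because step 9 removes it.

**Step 9**
Reactants: 10 α-hydroxysilane
Product: 11 {4,6-bis(benzyloxy)-3-[4-(benzyloxy)benzyl]-2-[(S)-1-[4-(benzyloxy)phenyl]allyloxy]phenyl}[dimethyl(phenyl)silyl]methanone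
Conditions: Dess–Martin periodinane (1.5 equiv), CH2Cl2, 0 °C to rt, dark
Reagents that add atoms: none
Why: Dess–Martin oxidation of an α-hydroxysilane to the acylsilane under non-basic conditions that avoid Brook rearrangement and leave the alkene, the ethers and C2 untouched.

**Step 10**
Reactants: 11 aroylsilane with vinyl group
Product: 13 (R)-2-[4-(benzyloxy)phenyl]-2-{3,5-bis(benzyloxy)-2-[4-(benzyloxy)benzyl]-6-[dimethyl(phenyl)silylcarbonyl]phenoxy}acetaldehyde, via vicinal diol 12 (not isolated)
Conditions: OsO4 (2 mol %), NMO (1.5 equiv), acetone/H2O, rt, dark; then NaIO4 (1.5 equiv), pH 7 phosphate buffer, 0 °C, 30 min; extraction, used without chromatography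
Reagents that add atoms: N-methylmorpholine N-oxide C[N+]1([O-])CCOCC1 (oxygen relayed through OsO4); water O
Why: Upjohn dihydroxylation followed by periodate glycol cleavage (two-stage Lemieux–Johnson sequence), so the enolisable α-aryl-α-aryloxy aldehyde meets only a cold neutral medium for a short time and C2 should keep its configuration.

**Step 11**
Reactants: 13 aroylsilane aldehyde
Product: 16 (2R,3R)-5,7-bis(benzyloxy)-8-[4-(benzyloxy)benzyl]-2-[4-(benzyloxy)phenyl]-3-hydroxychroman-4-one, via siloxycarbene 14 (not isolated), via silyl ether 15 (not isolated)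
Conditions: hν (420 nm LED), dry degassed toluene (5 mM), 4 Å molecular sieves, 10 °C, Ar; then filtration, 1 M aq. HCl, THF, rt
Reagents that add atoms: none
Why: Proposed new method: irradiation into the n→π* band of the aroylsilane moves silicon from C4 to the carbonyl oxygen (photochemical 1,2-Brook shift) and gives the singlet nucleophilic siloxycarbene 14, whose carbene carbon C4 attacks the formyl carbon C3; the alkoxide/oxocarbenium zwitterion, or the strained 2-siloxyoxirane it can collapse to (the species a Rubottom oxidation passes through), relaxes by a 1,4-shift of silicon from O4 to O3 to give 15, and dilute acid then frees the C3 hydroxyl. The closest known reaction type is the light-induced intermolecular coupling of aroylsilanes with aldehydes or activated ketones to α-siloxy ketones (formal cross-benzoin reaction), which has not been used to close a ring onto an α-aryloxy aldehyde. Ring C closes in the 6-exo-trig mode (C4, C4a, C8a, O1, C2, C3), with the formyl oxygen staying outside the ring. The new C3 stereocenter is controlled by C2: in the chair-like transition state ring B is equatorial and the formyl C=O stands antiperiplanar to the C2–O1 bond (Cornforth-type dipole minimisation), so O3 becomes equatorial and trans to ring B, which is (2R,3R). The step needs regiospecific umpolung (C4 donor, C3 acceptor), secured because only the acylsilane absorbs at 420 nm, and it needs an untouched acidic C2–H, secured by the absence of base and of nucleophilic catalysts, which would cause enolisation, five-ring aldol closure of C2 onto C4, or expulsion of the ring A phenoxide from the α-aryloxy aldehyde. Carbene that finds no partner reverts thermally to 13, and high dilution together with dry solvent should suppress intermolecular coupling and O–H insertion.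

**Step 12**
Reactants: 16 tetra-O-benzyl flavanonol
Product: 17 (2R,3R)-3,5,7-trihydroxy-8-(4-hydroxybenzyl)-2-(4-hydroxyphenyl)chroman-4-one (target)
Conditions: H2 (1 atm), 10% Pd/C, EtOAc/MeOH, rt
Reagents that add atoms: none
Why: Catalytic hydrogenolysis of four aryl benzyl ethers under neutral conditions, which is standard for benzylated dihydroflavonols and should leave the C4 ketone, the C2–O1 bond, the diarylmethane and both stereocenters intact if stopped after the calculated uptake.

**Compound list**
1 | 3,5-bis(benzyloxy)phenol | Oc1cc(OCc2ccccc2)cc(OCc2ccccc2)c1 | starting material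
2 | 4-(benzyloxy)benzaldehyde | O=Cc1ccc(OCc2ccccc2)cc1 | starting material
3 | 5,7-bis(benzyloxy)-4-[4-(benzyloxy)phenyl]-2-phenyl-4H-1,3,2-benzodioxaborinine (racemic) | c1ccccc1B1Oc2cc(OCc3ccccc3)cc(OCc3ccccc3)c2C(c2ccc(OCc3ccccc3)cc2)O1 | intermediate
4 | 3,5-bis(benzyloxy)-2-[4-(benzyloxy)benzyl]phenol | Oc1cc(OCc2ccccc2)cc(OCc2ccccc2)c1Cc1ccc(OCc2ccccc2)cc1 | intermediate
5 | 4,6-bis(benzyloxy)-3-[4-(benzyloxy)benzyl]-2-hydroxybenzaldehyde | O=Cc1c(O)c(Cc2ccc(OCc3ccccc3)cc2)c(OCc2ccccc2)cc1OCc1ccccc1 | intermediate
6 | ethyl (E)-3-[4-(benzyloxy)phenyl]acrylate | CCOC(=O)/C=C/c1ccc(OCc2ccccc2)cc1 | intermediate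
7 | (E)-3-[4-(benzyloxy)phenyl]prop-2-en-1-ol | OC/C=C/c1ccc(OCc2ccccc2)cc1 | intermediate
8 | (E)-3-[4-(benzyloxy)phenyl]allyl methyl carbonate | COC(=O)OC/C=C/c1ccc(OCc2ccccc2)cc1 | intermediate
9 | (S)-4,6-bis(benzyloxy)-3-[4-(benzyloxy)benzyl]-2-{1-[4-(benzyloxy)phenyl]allyloxy}benzaldehyde | O=Cc1c(OCc2ccccc2)cc(OCc2ccccc2)c(Cc2ccc(OCc3ccccc3)cc2)c1O[C@H](c1ccc(OCc2ccccc2)cc1)C=C | intermediate
10 | α-hydroxysilane from 9, (S) at the ether carbon, both carbinol epimers | OC([Si](C)(C)c1ccccc1)c1c(OCc2ccccc2)cc(OCc2ccccc2)c(Cc2ccc(OCc3ccccc3)cc2)c1O[C@H](c1ccc(OCc2ccccc2)cc1)C=C | intermediate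
11 | aroyl(dimethyl)phenylsilane with (S)-1-arylallyl ether | O=C([Si](C)(C)c1ccccc1)c1c(OCc2ccccc2)cc(OCc2ccccc2)c(Cc2ccc(OCc3ccccc3)cc2)c1O[C@H](c1ccc(OCc2ccccc2)cc1)C=C | intermediate
12 | vicinal diol from 11 (both carbinol epimers) | O=C([Si](C)(C)c1ccccc1)c1c(OCc2ccccc2)cc(OCc2ccccc2)c(Cc2ccc(OCc3ccccc3)cc2)c1O[C@H](c1ccc(OCc2ccccc2)cc1)C(O)CO | intermediate
13 | (R)-2-[4-(benzyloxy)phenyl]-2-{3,5-bis(benzyloxy)-2-[4-(benzyloxy)benzyl]-6-[dimethyl(phenyl)silylcarbonyl]phenoxy}acetaldehyde | O=C([Si](C)(C)c1ccccc1)c1c(OCc2ccccc2)cc(OCc2ccccc2)c(Cc2ccc(OCc3ccccc3)cc2)c1O[C@H](c1ccc(OCc2ccccc2)cc1)C=O | intermediate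
14 | aryl[dimethyl(phenyl)siloxy]carbene from 13 | C[Si](C)(c1ccccc1)O[C]c1c(OCc2ccccc2)cc(OCc2ccccc2)c(Cc2ccc(OCc3ccccc3)cc2)c1O[C@H](c1ccc(OCc2ccccc2)cc1)C=O | intermediate
15 | (2R,3R)-5,7-bis(benzyloxy)-8-[4-(benzyloxy)benzyl]-2-[4-(benzyloxy)phenyl]-3-[dimethyl(phenyl)silyloxy]chroman-4-one | O=C1c2c(OCc3ccccc3)cc(OCc3ccccc3)c(Cc3ccc(OCc4ccccc4)cc3)c2O[C@H](c2ccc(OCc3ccccc3)cc2)[C@H]1O[Si](C)(C)c1ccccc1 | intermediate
16 | (2R,3R)-5,7-bis(benzyloxy)-8-[4-(benzyloxy)benzyl]-2-[4-(benzyloxy)phenyl]-3-hydroxychroman-4-one | O=C1c2c(OCc3ccccc3)cc(OCc3ccccc3)c(Cc3ccc(OCc4ccccc4)cc3)c2O[C@H](c2ccc(OCc3ccccc3)cc2)[C@H]1O | intermediate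
17 | (2R,3R)-3,5,7-trihydroxy-8-(4-hydroxybenzyl)-2-(4-hydroxyphenyl)chroman-4-one | O=C1c2c(O)cc(O)c(Cc3ccc(O)cc3)c2O[C@H](c2ccc(O)cc2)[C@H]1O | target

**Total step count:** 12. **Longest linear sequence:** 9 steps (steps 1–3 or 4–6, then 7–12).

**Steps most likely to fail**

1. **Step 11** (the proposed new method).
   - What may go wrong: capture of the carbene by the formyl group may lose against reversion, against hydrogen abstraction from benzylic ether C–H bonds by the excited acylsilane, or against O–H insertion of residual water. Facial selectivity at C3 may also be poor.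
   - Fallback: it uses only known chemistry, sets out from 9 and comes back at 16. Wittig methylenation of the formyl group of 9 (MePPh3Br, KOt-Bu, THF, 0 °C) would give the vinylarene diene F1. Ring-closing metathesis (second-generation Grubbs catalyst, CH2Cl2, 40 °C) would close the same C3–C4 bond as an alkene and give the (S)-flav-3-ene F2. OsO4/NMO dihydroxylation, which on flav-3-enes takes place on the face opposite ring B, would give the 2,3-trans-3,4-cis flavan-3,4-diol F3. Activated MnO2 (CH2Cl2, rt) would oxidise only the benzylic C4 carbinol and deliver 16.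

2. **Step 7.**
   - What may go wrong: attack of the doubly ortho-substituted, hydrogen-bonded and weakly nucleophilic phenoxide on the allyl-iridium species may be slow. This would allow drift to the linear ether and erosion of enantiopurity through re-ionisation of the product.
   - Fallback: it sets out from 2 and 5 and comes back at 9. It replaces the allyl-metal electrophile by a linear copper allenylidene, whose remote γ-carbon is less sensitive to the ortho substituents and whose product cannot re-ionise. Addition of HC≡CMgBr to 2 (THF, 0 °C) would give the racemic propargylic alcohol F4. Acetylation (Ac2O, pyridine) would give the propargylic acetate F5. Copper-catalysed enantioselective propargylic etherification of 5 with F5 (CuOTf·0.5C6H6, chiral 2,6-bis(4-phenyloxazolin-2-yl)pyridine, i-Pr2NEt, ClCH2CH2Cl, 0 °C) would give the (S)-propargyl aryl ether F6. Semihydrogenation (H2, Pd/CaCO3 poisoned with Pb(OAc)2, quinoline, EtOAc) would give 9.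

3. **Step 10.**
   - What may go wrong: the freshly formed α-aryl-α-aryloxy aldehyde may enolise in the aqueous medium, with loss of configuration at C2, or the acylsilane may suffer oxidative or hydrolytic damage.
   - Fallback: it sets out from 10 and comes back at 13. The order of events changes so that the acylsilane never meets an aqueous oxidant and the aldehyde is released by an anhydrous oxidation just before irradiation. OsO4/NMO on 10 would give the silyl carbinol triol F7. NaIO4 at 0 °C would give the silyl carbinol aldehyde F8, which NaBH4 added to the same flask would reduce at once to the configurationally stable silyl carbinol primary alcohol F9. F9 can be purified and enriched by crystallisation. Dess–Martin periodinane (2.5 equiv, CH2Cl2, 0 °C) would then oxidise both carbinols in one operation to 13.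

**Further compounds**
F1 | step 11 | (S)-1,5-bis(benzyloxy)-4-[4-(benzyloxy)benzyl]-3-{1-[4-(benzyloxy)phenyl]allyloxy}-2-vinylbenzene (vinylarene diene) | C=Cc1c(OCc2ccccc2)cc(OCc2ccccc2)c(Cc2ccc(OCc3ccccc3)cc2)c1O[C@H](c1ccc(OCc2ccccc2)cc1)C=C
F2 | step 11 | (S)-5,7-bis(benzyloxy)-8-[4-(benzyloxy)benzyl]-2-[4-(benzyloxy)phenyl]-2H-chromene ((S)-flav-3-ene) | C1=C[C@@H](c2ccc(OCc3ccccc3)cc2)Oc2c1c(OCc1ccccc1)cc(OCc1ccccc1)c2Cc1ccc(OCc2ccccc2)cc1
F3 | step 11 | (2R,3S,4S)-5,7-bis(benzyloxy)-8-[4-(benzyloxy)benzyl]-2-[4-(benzyloxy)phenyl]chromane-3,4-diol (2,3-trans-3,4-cis flavan-3,4-diol) | O[C@H]1c2c(OCc3ccccc3)cc(OCc3ccccc3)c(Cc3ccc(OCc4ccccc4)cc3)c2O[C@H](c2ccc(OCc3ccccc3)cc2)[C@H]1O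
F4 | step 7 | 1-[4-(benzyloxy)phenyl]prop-2-yn-1-ol (racemic propargylic alcohol) | C#CC(O)c1ccc(OCc2ccccc2)cc1
F5 | step 7 | 1-[4-(benzyloxy)phenyl]prop-2-yn-1-yl acetate (propargylic acetate) | C#CC(OC(C)=O)c1ccc(OCc2ccccc2)cc1
F6 | step 7 | (S)-4,6-bis(benzyloxy)-3-[4-(benzyloxy)benzyl]-2-{1-[4-(benzyloxy)phenyl]prop-2-yn-1-yloxy}benzaldehyde ((S)-propargyl aryl ether) | O=Cc1c(OCc2ccccc2)cc(OCc2ccccc2)c(Cc2ccc(OCc3ccccc3)cc2)c1O[C@H](c1ccc(OCc2ccccc2)cc1)C#C
F7 | step 10 | silyl carbinol triol from 10 (carbinol epimers) | OC([Si](C)(C)c1ccccc1)c1c(OCc2ccccc2)cc(OCc2ccccc2)c(Cc2ccc(OCc3ccccc3)cc2)c1O[C@H](c1ccc(OCc2ccccc2)cc1)C(O)CO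
F8 | step 10 | silyl carbinol aldehyde, (R) at the ether carbon | OC([Si](C)(C)c1ccccc1)c1c(OCc2ccccc2)cc(OCc2ccccc2)c(Cc2ccc(OCc3ccccc3)cc2)c1O[C@H](c1ccc(OCc2ccccc2)cc1)C=O
F9 | step 10 | silyl carbinol primary alcohol, (R) at the ether carbon | OC([Si](C)(C)c1ccccc1)c1c(OCc2ccccc2)cc(OCc2ccccc2)c(Cc2ccc(OCc3ccccc3)cc2)c1O[C@H](c1ccc(OCc2ccccc2)cc1)CO
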